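**Retrosynthetic overview**

1. Ring numbering used here: C1 = ring C=O next to the carbinol, C2 = acyl-bearing carbon, C3 = enol carbon, C4 and C5 = CH2, C6 = CH(OH). Enabling feature: C3 and C6 both carry oxygen and are joined by C4–C5, so the C6 oxygen can be tied back to C3 as a γ-butyrolactone (O, C3, C4, C5, C6) that already bears C1 as an exocyclic carbonyl. C2 lies between three carbonyls, so the product is a strongly acidic triketone that drains the equilibrium.
2. C2–C3 is disconnected as an intramolecular Claisen acyl transfer that expands the five-membered lactone to the six-membered carbocycle and frees the C6 hydroxyl. C1–C2 is a Claisen acylation. Both are run in one pot from methyl ketone 6 and lactone acid chloride 8; the (S)-centre comes from the chiral pool and no protecting group is used.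
3. Ketone 6 comes from Tsuji–Wacker oxidation of diene 5, made by copper-catalysed sp3–sp3 coupling of tosylate 2 (E-alkene bought in 1) with the Grignard reagent of bromide 3.
4. Ring order: the lactone ring of 7 is the only ring carried; the carbocycle is the only ring formed, in the last step.

Key step: step 5

Remark on the chemistry: the target is drawn as one enol tautomer of a (4S)-2-acyl-4-hydroxycyclohexane-1,3-dione; the tautomers equilibrate, so the route has to deliver the triketone oxidation level, the (S)-carbinol and the E-alkene.

**Route**

Step 1
Reactants: 1 (E)-hex-4-en-1-ol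
Product: 2 (E)-hex-4-en-1-yl 4-methylbenzenesulfonate
Conditions: TsCl (1.2 equiv), Et3N (1.5 equiv), DMAP (5 mol %), CH2Cl2, 0 °C → rt
Reagents that add atoms: p-toluenesulfonyl chloride, Cc1ccc(cc1)S(=O)(=O)Cl
Why: Tosylation of a primary alcohol; the E-alkene is not involved and no stereocentre is formed.

Step 2
Reactants: 2 (E)-hex-4-en-1-yl 4-methylbenzenesulfonate; 3 11-bromoundec-1-ene
Product: 5 (E)-heptadeca-1,15-diene, via undec-10-enylmagnesium bromide 4 (not isolated)
Conditions: 3 (1.3 equiv), Mg, THF, rt → 40 °C; then 2, Li2CuCl4 (3 mol %), THF, −78 °C → rt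
Reagents that add atoms: none
Why: Copper-catalysed cross-coupling of a primary alkyl Grignard reagent with a primary tosylate (Fouquet–Schlosser type); neither alkene is allylic to a reacting carbon, so the E geometry should be kept and no stereocentre is formed.

Step 3
Reactants: 5 (E)-heptadeca-1,15-diene
Product: 6 (E)-heptadec-15-en-2-one
Conditions: PdCl2 (10 mol %), CuCl (cat.), O2 (1 atm), DMA/H2O, rt
Reagents that add atoms: water, O
Why: Tsuji–Wacker oxidation by Markovnikov hydroxypalladation and β-hydride elimination at the monosubstituted alkene, which binds Pd(II) far better than the 1,2-disubstituted E-alkene, so only the terminal alkene should become the methyl ketone; no stereocentre is formed.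

Step 4
Reactants: 7 (S)-5-oxotetrahydrofuran-2-carboxylic acid
Product: 8 (S)-5-oxotetrahydrofuran-2-carbonyl chloride
Conditions: (COCl)2 (1.3 equiv), DMF (cat.), CH2Cl2, 0 °C → rt; evaporated with toluene, used crude
Reagents that add atoms: oxalyl chloride, ClC(=O)C(=O)Cl
Why: Acid chloride formation through the Vilsmeier-type chloroiminium catalyst under base-free conditions, so the α-oxygenated stereocentre (the future C6) has no pathway to enolise and the lactone is inert.

Step 5
Reactants: 6 (E)-heptadec-15-en-2-one; 8 (S)-5-oxotetrahydrofuran-2-carbonyl chloride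
Product: 12 (6S)-2-[(14E)-hexadec-14-enoyl]-3,6-dihydroxycyclohex-2-en-1-one, via lithium enolate 9 (not isolated), via diketo lactone 10 (not isolated), via bridged alkoxide 11 (not isolated)
Conditions: 6, LiHMDS (2.05 equiv), THF, −78 °C; then 8 (1.0 equiv), −78 °C; then DMPU, −78 → 60 °C; 1 M HCl
Reagents that add atoms: none
Why: Kinetic deprotonation of 6 on the methyl side gives 9, which is C-acylated by 8 (Claisen-type acylation of a lithium enolate by an acid chloride), and the second equivalent of LiHMDS turns the new β-diketone 10 into its lithium enolate, whose central carbon (the future C2) is nucleophilic and stands two atoms away from the lactone carbon C6. On warming, this carbon attacks the lactone carbonyl (the future C3) in a 6-exo-trig Dieckmann-type closure to the 7-oxabicyclo[2.2.1]heptane alkoxide 11, and collapse of 11 with cleavage of the bridging C3–O bond turns the five-membered lactone ring (O, C3, C4, C5, C6) into the six-membered carbocycle (C1–C6) and frees the ring oxygen as the C6 hydroxyl. The closest known reaction types are the Dieckmann step of phthalide (Hauser–Kraus type) annulations, which passes through the same bridged tetrahedral intermediate of a γ-lactone, and the base-induced cyclisation of 5,7-dioxoalkanoates to 2-acylcyclohexane-1,3-diones. No new stereocentre remains: C6 comes from 7 with its C–O and C–H bonds untouched, and the centres of 11 at C2 and C3 vanish again in 12. The step needs C- over O-acylation, attack by C2 rather than by the diketonate oxygens, and retention at C6: the lithium counter-ion at −78 °C favours C-acylation, O-attack is reversible whereas C-attack ends in the triketonate of 12 (a far weaker base than the diketonate of 10, which together with release of the lactone is the driving force), and with only enough base to form mono-anions nothing present should remove the C6–H.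

**Compound list**

1 | (E)-hex-4-en-1-ol | C/C=C/CCCO | starting material
2 | (E)-hex-4-en-1-yl 4-methylbenzenesulfonate | C/C=C/CCCOS(=O)(=O)c1ccc(C)cc1 | intermediate
3 | 11-bromoundec-1-ene | C=CCCCCCCCCCBr | starting material
4 | undec-10-enylmagnesium bromide | C=CCCCCCCCCC[Mg]Br | intermediate (not isolated)
5 | (E)-heptadeca-1,15-diene | C=CCCCCCCCCCCCC/C=C/C | intermediate
6 | (E)-heptadec-15-en-2-one | CC(=O)CCCCCCCCCCCC/C=C/C | intermediate
7 | (S)-5-oxotetrahydrofuran-2-carboxylic acid | OC(=O)[C@@H]1CCC(=O)O1 | starting material
8 | (S)-5-oxotetrahydrofuran-2-carbonyl chloride | ClC(=O)[C@@H]1CCC(=O)O1 | intermediate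
9 | lithium (E)-heptadeca-1,15-dien-2-olate | C=C(O[Li])CCCCCCCCCCCC/C=C/C | intermediate (not isolated)
10 | (S)-5-[(E)-3-oxooctadec-16-enoyl]dihydrofuran-2(3H)-one, present in the flask as its lithium enolate | C/C=C/CCCCCCCCCCCCC(=O)CC(=O)[C@@H]1CCC(=O)O1 | intermediate (not isolated)
11 | lithium (1R,4S)-2-[(14E)-hexadec-14-enoyl]-3-oxo-7-oxabicyclo[2.2.1]heptan-1-olate, bridged tetrahedral intermediate, either configuration at C2 | C/C=C/CCCCCCCCCCCCC(=O)C1C(=O)[C@@H]2CC[C@@]1(O[Li])O2 | intermediate (not isolated)
12 | (6S)-2-[(14E)-hexadec-14-enoyl]-3,6-dihydroxycyclohex-2-en-1-one | C/C=C/CCCCCCCCCCCCC(=O)C1=C(O)CC[C@H](O)C1=O | target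

**Step count and risks**

Total step count: 5. Longest linear sequence: 4 steps (steps 1, 2, 3, 5).

Steps most likely to fail:

1. Step 5. The enolate 9 may be acylated on oxygen or twice, and 6 may enolise partly on the methylene side. Acid chloride 8 may lose its configuration through ketene formation under the basic conditions. The chelated lithium diketonate may attack the lactone only slowly, because the bridged transition state is strained. Fallback (sets out from 6, uses 8, passes 10 as an isolated compound and comes back to the route at 12): the two bond formations are separated and both are run under soft conditions. The enolate of 6 (LiHMDS, THF, −78 °C) is carboxylated with di-tert-butyl dicarbonate to tert-butyl (E)-3-oxooctadec-16-enoate F1, which is freed from its regioisomer. Its magnesium enolate (MgCl2, pyridine, CH2Cl2, 0 °C) is C-acylated by 8 to tert-butyl (16E)-3-oxo-2-[(2S)-5-oxooxolane-2-carbonyl]octadec-16-enoate F2; pyridine is too weak a base to turn 8 into a ketene. TFA in CH2Cl2 cleaves the tert-butyl ester to (16E)-3-oxo-2-[(2S)-5-oxooxolane-2-carbonyl]octadec-16-enoic acid F3, which loses CO2 on warming and gives 10. Isolated 10 is then ring-expanded by alkoxide relay instead of direct attack: NaOMe in MeOH opens the lactone reversibly to methyl (4S,20E)-4-hydroxy-5,7-dioxodocos-20-enoate F4, whose unstrained 6-exo-trig Dieckmann closure should give 12 after acidification.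

2. Step 3. Discrimination between the two alkenes may be incomplete, and palladium hydride species may cause migration or E/Z scrambling of the propenyl double bond. Fallback (sets out from 5 and comes back at 6): Markovnikov hydration by oxymercuration and demercuration, then alcohol oxidation. Hg(OAc)2 in THF/H2O adds to the monosubstituted alkene of 5, which reacts much faster than the trans-disubstituted one and without double-bond migration, to give (E)-(2-hydroxyheptadec-15-en-1-yl)mercury acetate F5. NaBH4/NaOH replaces mercury by hydrogen to give racemic (E)-heptadec-15-en-2-ol F6, and Ley–Griffith oxidation (TPAP cat., NMO, CH2Cl2) gives 6.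

3. Step 2. The Grignard reagent may homocouple, the tosylate may be reduced or eliminated, and the copper-catalysed coupling may stall. Fallback (sets out from 3, uses 2 and comes back at 5): sulfone alkylation and reductive desulfonylation. Bromide 3 and sodium benzenesulfinate (DMF, 60 °C) give undec-10-en-1-yl phenyl sulfone F7. Its α-lithio derivative (n-BuLi, THF, −78 °C) is alkylated with 2 to give [(E)-heptadeca-1,15-dien-11-yl]sulfonylbenzene F8, and sodium amalgam (Na2HPO4, MeOH, −20 °C) removes the sulfonyl group to give 5.

Further compounds
F1 | step 5 | tert-butyl (E)-3-oxooctadec-16-enoate | C/C=C/CCCCCCCCCCCCC(=O)CC(=O)OC(C)(C)C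
F2 | step 5 | tert-butyl (16E)-3-oxo-2-[(2S)-5-oxooxolane-2-carbonyl]octadec-16-enoate | C/C=C/CCCCCCCCCCCCC(=O)C(C(=O)OC(C)(C)C)C(=O)[C@@H]1CCC(=O)O1
F3 | step 5 | (16E)-3-oxo-2-[(2S)-5-oxooxolane-2-carbonyl]octadec-16-enoic acid | C/C=C/CCCCCCCCCCCCC(=O)C(C(=O)O)C(=O)[C@@H]1CCC(=O)O1
F4 | step 5 | methyl (4S,20E)-4-hydroxy-5,7-dioxodocos-20-enoate | C/C=C/CCCCCCCCCCCCC(=O)CC(=O)[C@@H](O)CCC(=O)OC
F5 | step 3 | (E)-(2-hydroxyheptadec-15-en-1-yl)mercury acetate, racemic | CC(=O)O[Hg]CC(O)CCCCCCCCCCCC/C=C/C
F6 | step 3 | (E)-heptadec-15-en-2-ol, racemic | CC(O)CCCCCCCCCCCC/C=C/C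
F7 | step 2 | undec-10-en-1-yl phenyl sulfone | C=CCCCCCCCCCS(=O)(=O)c1ccccc1
F8 | step 2 | [(E)-heptadeca-1,15-dien-11-yl]sulfonylbenzene, racemic | C=CCCCCCCCCC(CCC/C=C/C)S(=O)(=O)c1ccccc1
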